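Assumption: the SMILES is read as 1S,2R,4aR,8aR in the acid (both angular methyls and the C1 carboxyl on one face, the C2 methyl on the other) and S at glycerol C2; (S)-Wieland–Miescher ketone, (S)-glycidol and 5-iodo-2-methylpent-2-ene are taken as catalogue compounds.

**Retrosynthetic overview**
1. Target ⇒ acid 13 + (R)-PMB glycidyl ether 16: carboxylate opening of the epoxide, acetylation of the new secondary OH, PMB removal last.
2. C5–side-chain bond and C5=C6 alkene ⇒ alkenyl triflate 10 + homoprenyl iodide 11 by a new Pd/norbornene vicinal C–H alkylation with ipso hydride (net alkylative 1,2-transposition).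
3. C4a quaternary methyl and the triflate ⇒ octalenone 8 by cis-selective Me2CuLi addition and enolate triflation.
4. C2 methyl and C1 ester ⇒ set earlier on the rigid octalin (ketone → enol triflate → ester 5 → Me2CuLi anti to the angular methyl), with the enone masked as a dithiolane.
5. Ring order: no ring is formed; both come from (S)-Wieland–Miescher ketone (its saturated-ketone ring becomes ring A, C1–C4; its enone ring becomes ring B, C5–C8).

**Route**

Step 1
Reactants: 1 (S)-Wieland–Miescher ketone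
Product: 2 (8aS)-6,6-(ethane-1,2-diyldisulfanyl)-8a-methyl-3,4,6,7,8,8a-hexahydronaphthalen-1(2H)-one
Conditions: HS(CH2)2SH (1.05 equiv), p-TsOH·H2O (cat.), AcOH, rt
Reagents that add atoms: ethane-1,2-dithiol (SCCS)
Why: Acid-catalysed thioketalisation is chemoselective for the unhindered conjugated C6 carbonyl over the neopentylic C1 ketone, the C4a=C5 alkene stays in place and no stereocentre is touched.

Step 2
Reactants: 2 dithiolane ketone
Product: 4 (8aS)-6,6-(ethane-1,2-diyldisulfanyl)-8a-methyl-3,4,6,7,8,8a-hexahydronaphthalen-1-yl trifluoromethanesulfonate, via potassium enolate 3 (not isolated)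
Conditions: KN(SiMe3)2, THF, −78 °C; PhNTf2, −78 → 0 °C; dilute HCl wash
Reagents that add atoms: N-phenylbis(trifluoromethanesulfonimide) (FC(F)(F)S(=O)(=O)N(c1ccccc1)S(=O)(=O)C(F)(F)F)
Why: Enolisation of the C1 ketone can only go towards C2 because C8a is quaternary, and O-sulfonylation of the enolate gives the enol triflate (enolate triflation).

Step 3
Reactants: 4 enol triflate
Product: 5 methyl (8aS)-6,6-(ethane-1,2-diyldisulfanyl)-8a-methyl-3,4,6,7,8,8a-hexahydronaphthalene-1-carboxylate
Conditions: Pd(OAc)2 (5 mol %), PPh3 (10 mol %), CO (1 atm), MeOH, Et3N, DMF, 60 °C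
Reagents that add atoms: carbon monoxide ([C-]#[O+]); methanol (CO)
Why: Palladium-catalysed alkoxycarbonylation of an alkenyl triflate (oxidative addition, CO insertion, methanolysis) gives the conjugated ester, with the dithiolane and the ring B alkene as spectators.

Step 4
Reactants: 5 unsaturated ester
Product: 7 methyl (1S,2R,8aR)-6,6-(ethane-1,2-diyldisulfanyl)-2,8a-dimethyl-1,2,3,4,6,7,8,8a-octahydronaphthalene-1-carboxylate, via silyl ketene acetal 6 (not isolated)
Conditions: Me2CuLi (3 equiv), Me3SiCl (5 equiv), THF, −78 → −30 °C; aq NH4Cl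
Reagents that add atoms: lithium dimethylcuprate ([Li+].C[Cu-]C)
Why: Me3SiCl-accelerated cuprate conjugate (Michael) addition to the cyclohexenecarboxylate: in the rigid octalin the 8a-methyl is pseudo-axial and 1,3 to C2, so methyl enters C2 from the opposite face (2R), and protonation of the ketene acetal at C1 from that same open face gives the equatorial ester (1S); any C1 epimer is equilibrated in step 8.

Step 5
Reactants: 7 saturated ester dithiolane
Product: 8 methyl (1S,2R,8aR)-2,8a-dimethyl-6-oxo-1,2,3,4,6,7,8,8a-octahydronaphthalene-1-carboxylate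
Conditions: MeI (excess), CaCO3, MeCN/H2O (4:1), 50 °C
Reagents that add atoms: water (O)
Why: Alkylative hydrolysis of the allylic dithiolane (S-methylation, thionium ion, attack of water) unmasks the enone without touching the ester or the stereocentres.

Step 6
Reactants: 8 octalenone ester
Product: 10 methyl (1S,2R,4aR,8aR)-2,4a,8a-trimethyl-6-(trifluoromethylsulfonyloxy)-1,2,3,4,4a,7,8,8a-octahydronaphthalene-1-carboxylate, via lithium enolate 9 (not isolated)
Conditions: Me2CuLi (2 equiv), Et2O, −20 → 0 °C; then N-(5-chloropyridin-2-yl)bis(trifluoromethanesulfonimide), THF, −78 → 0 °C; aq NH4Cl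
Reagents that add atoms: lithium dimethylcuprate ([Li+].C[Cu-]C); N-(5-chloropyridin-2-yl)bis(trifluoromethanesulfonimide) (FC(F)(F)S(=O)(=O)N(c1ccc(Cl)cn1)S(=O)(=O)C(F)(F)F)
Why: Cuprate conjugate addition to the octalenone occurs by axial attack on the enone ring, giving the cis-fused decalin with the new C4a methyl cis to the 8a-methyl (4aR), and the regiodefined C5=C6 enolate is trapped on oxygen (enolate triflation).

Step 7
Reactants: 10 alkenyl triflate; 11 5-iodo-2-methylpent-2-ene
Product: 12 methyl (1S,2R,4aR,8aR)-2,4a,8a-trimethyl-5-(4-methylpent-3-en-1-yl)-1,2,3,4,4a,7,8,8a-octahydronaphthalene-1-carboxylate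
Conditions: Pd(OAc)2 (10 mol %), P(2-furyl)3 (25 mol %), N-methylbicyclo[2.2.1]hept-2-ene-2-carboxamide (50 mol %), 11 (3 equiv), HCO2Na (1.5 equiv), Cs2CO3 (2.5 equiv), 1,4-dioxane, 90 °C
Reagents that add atoms: none
Why: Proposed new method: a Pd/norbornene relay on the alkenyl triflate, in which zerovalent palladium inserts into C6–OTf, the alkenylpalladium adds across the norbornene, carbonate-assisted metalation of the neighbouring vinylic C5–H closes a five-membered palladacycle, iodide 11 adds oxidatively to give tetravalent palladium and C5–C(sp3) reductive elimination forms the side-chain bond, the now crowded C5 drives β-carbon elimination of norbornene, and formate-derived hydride ends the cycle at C6, so the alkene stays at C5=C6 and no stereocentre is touched; the closest known reaction type is the Catellani ortho-alkylation of aryl halides with ipso hydride termination and its alkenyl (pseudo)halide variants, not shown for a vinylic C–H flanked by two contiguous quaternary carbons.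

Step 8
Reactants: 12 methyl ester
Product: 13 (1S,2R,4aR,8aR)-2,4a,8a-trimethyl-5-(4-methylpent-3-en-1-yl)-1,2,3,4,4a,7,8,8a-octahydronaphthalene-1-carboxylic acid
Conditions: NaOMe (0.3 equiv), MeOH, 60 °C; evaporate; NaSEt (5 equiv), DMF, 90 °C; then 1 M HCl
Reagents that add atoms: none
Why: Methoxide equilibrates C1 to the ester that is equatorial and trans to the C2 methyl (the epimer would be 1,3-diaxial to C5), then SN2 demethylation by thiolate frees the hindered acid without attack at the acyl carbon.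

Step 9
Reactants: 14 (S)-glycidol
Product: 16 (R)-2-{[(4-methoxybenzyl)oxy]methyl}oxirane, via sodium glycidoxide 15 (not isolated)
Conditions: NaH, THF/DMF, 0 °C; 4-MeOC6H4CH2Cl, n-Bu4NI (cat.), 0 °C → rt
Reagents that add atoms: 4-methoxybenzyl chloride (COc1ccc(CCl)cc1)
Why: Williamson etherification of the alkoxide leaves the stereocentre alone (a Payne shift of glycidoxide is degenerate), and the descriptor changes from S to R only through substituent priority.

Step 10
Reactants: 13 acid; 16 (R)-PMB glycidyl ether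
Product: 17 (2S)-2-hydroxy-3-[(4-methoxybenzyl)oxy]propyl (1S,2R,4aR,8aR)-2,4a,8a-trimethyl-5-(4-methylpent-3-en-1-yl)-1,2,3,4,4a,7,8,8a-octahydronaphthalene-1-carboxylate
Conditions: 16 (1.5 equiv), n-Bu4NBr (10 mol %), toluene, 100 °C
Reagents that add atoms: none
Why: Halide-catalysed SN2 opening of the terminal epoxide by the carboxylate at the CH2 carbon is insensitive to the hindered acyl group, and the untouched epoxide CH becomes glycerol C2 (S).

Step 11
Reactants: 17 hydroxy ester
Product: 18 (2S)-2-acetoxy-3-[(4-methoxybenzyl)oxy]propyl (1S,2R,4aR,8aR)-2,4a,8a-trimethyl-5-(4-methylpent-3-en-1-yl)-1,2,3,4,4a,7,8,8a-octahydronaphthalene-1-carboxylate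
Conditions: Ac2O, pyridine, DMAP (cat.), CH2Cl2, 0 °C
Reagents that add atoms: acetic anhydride (CC(=O)OC(C)=O)
Why: DMAP-catalysed acetylation of the only free hydroxyl, so no acyl migration is possible at this stage.

Step 12
Reactants: 18 PMB-protected diester
Product: 19 (2S)-2-acetoxy-3-hydroxypropyl (1S,2R,4aR,8aR)-2,4a,8a-trimethyl-5-(4-methylpent-3-en-1-yl)-1,2,3,4,4a,7,8,8a-octahydronaphthalene-1-carboxylate
Conditions: DDQ (1.5 equiv), CH2Cl2/pH 7 phosphate buffer (10:1), 0 °C
Reagents that add atoms: none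
Why: Oxidative PMB ether cleavage by DDQ (benzylic hydride abstraction, hemiacetal collapse) under buffered, cold conditions avoids migration of the 2-acetyl group to the freed primary hydroxyl.

**Compound list**
1 | (S)-Wieland–Miescher ketone, (8aS)-8a-methyl-3,4,8,8a-tetrahydronaphthalene-1,6(2H,7H)-dione | O=C1CCCC2=CC(=O)CC[C@]12C | starting material
2 | (8aS)-6,6-(ethane-1,2-diyldisulfanyl)-8a-methyl-3,4,6,7,8,8a-hexahydronaphthalen-1(2H)-one | O=C1CCCC2=CC3(SCCS3)CC[C@]12C | intermediate
3 | potassium C1=C2 enolate of 2 | [K+].[O-]C1=CCCC2=CC3(SCCS3)CC[C@]12C | intermediate (not isolated)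
4 | (8aS)-6,6-(ethane-1,2-diyldisulfanyl)-8a-methyl-3,4,6,7,8,8a-hexahydronaphthalen-1-yl trifluoromethanesulfonate | FC(F)(F)S(=O)(=O)OC1=CCCC2=CC3(SCCS3)CC[C@]12C | intermediate
5 | methyl (8aS)-6,6-(ethane-1,2-diyldisulfanyl)-8a-methyl-3,4,6,7,8,8a-hexahydronaphthalene-1-carboxylate | COC(=O)C1=CCCC2=CC3(SCCS3)CC[C@]12C | intermediate
6 | (2R,8aS) methyl trimethylsilyl ketene acetal at C1 of the C2-methylated octalin dithiolane | COC(O[Si](C)(C)C)=C1[C@H](C)CCC2=CC3(SCCS3)CC[C@]12C | intermediate (not isolated)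
7 | methyl (1S,2R,8aR)-6,6-(ethane-1,2-diyldisulfanyl)-2,8a-dimethyl-1,2,3,4,6,7,8,8a-octahydronaphthalene-1-carboxylate | COC(=O)[C@H]1[C@H](C)CCC2=CC3(SCCS3)CC[C@]12C | intermediate
8 | methyl (1S,2R,8aR)-2,8a-dimethyl-6-oxo-1,2,3,4,6,7,8,8a-octahydronaphthalene-1-carboxylate | COC(=O)[C@H]1[C@H](C)CCC2=CC(=O)CC[C@]12C | intermediate
9 | lithium C5=C6 enolate of methyl (1S,2R,4aR,8aR)-2,4a,8a-trimethyl-6-oxodecahydronaphthalene-1-carboxylate | [Li+].COC(=O)[C@H]1[C@H](C)CC[C@]2(C)C=C([O-])CC[C@]12C | intermediate (not isolated)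
10 | methyl (1S,2R,4aR,8aR)-2,4a,8a-trimethyl-6-(trifluoromethylsulfonyloxy)-1,2,3,4,4a,7,8,8a-octahydronaphthalene-1-carboxylate | COC(=O)[C@H]1[C@H](C)CC[C@]2(C)C=C(OS(=O)(=O)C(F)(F)F)CC[C@]12C | intermediate
11 | 5-iodo-2-methylpent-2-ene | CC(C)=CCCI | starting material
12 | methyl (1S,2R,4aR,8aR)-2,4a,8a-trimethyl-5-(4-methylpent-3-en-1-yl)-1,2,3,4,4a,7,8,8a-octahydronaphthalene-1-carboxylate | COC(=O)[C@H]1[C@H](C)CC[C@]2(C)C(CCC=C(C)C)=CCC[C@]12C | intermediate
13 | (1S,2R,4aR,8aR)-2,4a,8a-trimethyl-5-(4-methylpent-3-en-1-yl)-1,2,3,4,4a,7,8,8a-octahydronaphthalene-1-carboxylic acid | OC(=O)[C@H]1[C@H](C)CC[C@]2(C)C(CCC=C(C)C)=CCC[C@]12C | intermediate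
14 | (S)-glycidol | OC[C@H]1CO1 | starting material
15 | sodium (S)-glycidoxide | [Na+].[O-]C[C@H]1CO1 | intermediate (not isolated)
16 | (R)-2-{[(4-methoxybenzyl)oxy]methyl}oxirane | COc1ccc(COC[C@H]2CO2)cc1 | intermediate
17 | (2S)-2-hydroxy-3-[(4-methoxybenzyl)oxy]propyl ester of acid 13 | O[C@@H](COCc1ccc(OC)cc1)COC(=O)[C@H]1[C@H](C)CC[C@]2(C)C(CCC=C(C)C)=CCC[C@]12C | intermediate
18 | (2S)-2-acetoxy-3-[(4-methoxybenzyl)oxy]propyl ester of acid 13 | CC(=O)O[C@@H](COCc1ccc(OC)cc1)COC(=O)[C@H]1[C@H](C)CC[C@]2(C)C(CCC=C(C)C)=CCC[C@]12C | intermediate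
19 | (2S)-2-acetoxy-3-hydroxypropyl (1S,2R,4aR,8aR)-2,4a,8a-trimethyl-5-(4-methylpent-3-en-1-yl)-1,2,3,4,4a,7,8,8a-octahydronaphthalene-1-carboxylate (CNP0320437.1) | CC(=O)O[C@@H](CO)COC(=O)[C@H]1[C@H](C)CC[C@]2(C)C(CCC=C(C)C)=CCC[C@]12C | target

**Step count**
Total: 12 steps. Longest linear sequence: 11 steps (1 → 19 through steps 1–8 and 10–12); step 9 is a one-step side branch.

**Steps most likely to fail**

Step 7 (the proposed new step). Palladation of the C5–H next to the quaternary C4a may be slow, so that formate simply reduces the triflate or the norbornyl-palladium intermediate goes astray. The fallback uses known chemistry, sets out from 8 and comes back at 12. Enone 8 is converted with KOt-Bu in t-BuOH/THF to its extended enolate and alkylated at C5 with iodide 11, giving after reconjugation the tetrasubstituted enone methyl (1S,2R,8aR)-2,8a-dimethyl-5-(4-methylpent-3-en-1-yl)-6-oxo-1,2,3,4,6,7,8,8a-octahydronaphthalene-1-carboxylate F1. Conjugate addition of Me2CuLi and trapping with the chloropyridyl triflimide, as in step 6 but slower on the fully substituted enone, gives the enol triflate of the C4a-methylated ketone F2 (4a-methyl cis to 8a-methyl). Hydrogenolysis of the triflate with Pd(OAc)2/PPh3, HCO2H and n-Bu3N in DMF at 60 °C then gives 12.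

Step 4. The cuprate may add sluggishly to the hindered trisubstituted ester, or with incomplete facial selectivity at C2. The fallback sets C2 under thermodynamic control, sets out from 2 and comes back at 8. Ketone 2 is methylated at C2 (LiN(i-Pr)2, THF, −78 °C; MeI) and equilibrated with NaOMe/MeOH to the equatorial 2-methyl ketone F3, in which the methyl is trans to the 8a-methyl because the epimer would be 1,3-diaxial to it. Corey–Chaykovsky methylenation (Me3SI, n-BuLi, THF) gives the C1 spiro-epoxide F4. Lewis acid rearrangement (MgBr2·OEt2 or BF3·OEt2) gives the C1 carbaldehyde F5. MeI/CaCO3 in aqueous MeCN removes the dithiolane to give the enone aldehyde F6. Pinnick oxidation (NaClO2, NaH2PO4, 2-methylbut-2-ene) gives the enone acid F7, and Me3SiCHN2 in MeOH/toluene returns 8. C1 is still equilibrated in step 8.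

Step 6. Building a quaternary carbon next to a quaternary carbon by cuprate addition, followed by triflation in the same flask, may give low conversion or 1,2-addition. The fallback installs the angular methyl through a cyclopropane, sets out from 8 and comes back at 10. Luche reduction (NaBH4, CeCl3·7H2O, MeOH, −40 °C) gives the allylic alcohol F8 with the hydroxyl cis to the 8a-methyl. Hydroxyl-directed Simmons–Smith cyclopropanation (Et2Zn, CH2I2, CH2Cl2) gives the cyclopropyl carbinol F9 with the CH2 bridge cis to the 8a-methyl. Dess–Martin periodinane gives the cyclopropyl ketone F10. Li in liquid NH3/THF at −78 °C cleaves the C5–CH2 bond that overlaps with the carbonyl, which creates the C4a methyl and the C5=C6 lithium enolate 9; PhNTf2 traps it as 10.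

**Further compounds**
F1 | step 7 | methyl (1S,2R,8aR)-2,8a-dimethyl-5-(4-methylpent-3-en-1-yl)-6-oxo-1,2,3,4,6,7,8,8a-octahydronaphthalene-1-carboxylate | COC(=O)[C@H]1[C@H](C)CCC2=C(CCC=C(C)C)C(=O)CC[C@]12C
F2 | step 7 | methyl 2,4a,8a-trimethyl-5-(4-methylpent-3-en-1-yl)-6-(trifluoromethylsulfonyloxy)-1,2,3,4,4a,7,8,8a-octahydronaphthalene-1-carboxylate (ring stereocentres as in 12) | COC(=O)[C@H]1[C@H](C)CC[C@]2(C)C(CCC=C(C)C)=C(OS(=O)(=O)C(F)(F)F)CC[C@]12C
F3 | step 4 | (2R,8aS)-6,6-(ethane-1,2-diyldisulfanyl)-2,8a-dimethyl-3,4,6,7,8,8a-hexahydronaphthalen-1(2H)-one | O=C1[C@H](C)CCC2=CC3(SCCS3)CC[C@]12C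
F4 | step 4 | C1 spiro-oxirane of F3 (either configuration at C1) | C1OC12[C@H](C)CCC3=CC4(SCCS4)CC[C@]23C
F5 | step 4 | (1S,2R,8aR)-6,6-(ethane-1,2-diyldisulfanyl)-2,8a-dimethyl-1,2,3,4,6,7,8,8a-octahydronaphthalene-1-carbaldehyde | O=C[C@H]1[C@H](C)CCC2=CC3(SCCS3)CC[C@]12C
F6 | step 4 | (1S,2R,8aR)-2,8a-dimethyl-6-oxo-1,2,3,4,6,7,8,8a-octahydronaphthalene-1-carbaldehyde | O=C[C@H]1[C@H](C)CCC2=CC(=O)CC[C@]12C
F7 | step 4 | (1S,2R,8aR)-2,8a-dimethyl-6-oxo-1,2,3,4,6,7,8,8a-octahydronaphthalene-1-carboxylic acid | OC(=O)[C@H]1[C@H](C)CCC2=CC(=O)CC[C@]12C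
F8 | step 6 | methyl (1S,2R,6S,8aR)-6-hydroxy-2,8a-dimethyl-1,2,3,4,6,7,8,8a-octahydronaphthalene-1-carboxylate (hydroxyl cis to the 8a-methyl) | COC(=O)[C@H]1[C@H](C)CCC2=C[C@@H](O)CC[C@]12C
F9 | step 6 | 4a,5-methano (cyclopropane) derivative of F8 with CH2 and hydroxyl cis to the 8a-methyl | COC(=O)[C@H]1[C@H](C)CC[C@]23C[C@H]2[C@@H](O)CC[C@]13C
F10 | step 6 | cyclopropyl ketone from oxidation of F9 at C6 | COC(=O)[C@H]1[C@H](C)CC[C@]23C[C@H]2C(=O)CC[C@]13C
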